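The runs were computed for substances that don't exist; noise was put on by code.

A percentage of the charge can pass for a speed, and my two earlier runs set that trap.

| flask | substrate | reagent | free catalyst | temperature | remark | time |
|---|---|---|---|---|---|---|
| south-west | 0.60 M | 0.48 M | 1.2 mM | 0 °C | run made earlier |  |
| north-west | 0.20 M | 0.48 M | 1.2 mM | 0 °C | run made earlier |  |
| beta | 0.40 M | 0.480 M | 2.5 mM | 0 °C |  | 2.5 min |
| delta | 0.40 M | 0.480 M | 1.2 mM | 0 °C |  | 2.5 min |
| alpha | 0.40 M | 0.250 M | 1.2 mM | 0 °C |  | 2.5 min |
| theta | 0.40 M | 0.800 M | 1.2 mM | 15 °C |  | 2.5 min |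
| zeta | 0.40 M | 0.480 M | 0.60 mM | 0 °C |  | 2.5 min |

- south-west (time / s: product / %): 10.0: 2.3; 20.0: 3.8; 30.0: 6.2
- north-west (time / s: product / %): 10.0: 4.2; 20.0: 7.9; 30.0: 11.7

(readings scatter by 0.5 percentage points)

- ranking by amount of product, in percent of the substrate charged, from high to low, at 2.5 min (beta / delta / alpha / theta / zeta)
- the same order at 30 s (beta / delta / alpha / theta / zeta)
- the amount of product, in percent of the substrate charged of the flask you put first, at 2.5 min
- the amount of product, in percent of the substrate charged of the flask you put last, at 2.5 min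

- what may be going on: reagent + free catalyst -> catalyst intermediate A; substrate + catalyst intermediate A <-> catalyst intermediate B; catalyst intermediate C <-> by-product + catalyst intermediate D; catalyst intermediate B <-> catalyst intermediate C; 2 catalyst intermediate A <-> resting dimer; catalyst intermediate D -> free catalyst + product
- the earlier runs do not show what temperature does; that part of a forecast is a guess
- no earlier run changes the charge of free catalyst; that part of a forecast is a guess

1. At 30.0 s the north-west run stood at 11.7 % and the south-west run at 6.2 %, so south-west looked slower. In concentration, though, these readings put north-west at 0.780 mM s⁻¹ on average and south-west at 1.24 mM s⁻¹, so south-west read faster.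

2. I divided each charge by its rate. This gives a lifetime, the inverse of a pseudo-first-order constant: 256 s for north-west and 484 s for south-west.

3. For a saturating catalyst, rate = V·S/(K+S), so lifetime = (K+S)/V, a straight line in the charge. Delta's 0.40 M lies midway, so I took the mean, 370 s.

4. The number I carried is the substrate half-life, lifetime times ln(2): 257 s. Delta's 2.5 min holds 0.585 half-lives. That leaves 66.7 % of its substrate and gives 33.3 % product. On that line the lifetime shortens as substrate falls, so I held this figure as low.

5. No run varied the catalyst. I guessed that the half-life scales inversely with its charge, which gave beta 57.0 % and zeta 18.3 %.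

6. No run showed temperature either. I guessed that theta's warming cut the half-life by a factor of 3 and gave its extra reagent nothing, which made 70.4 %.

7. Alpha's reagent is the limiting reagent and caps product at 62.5 %. I placed alpha between delta and zeta by judgement, at both times.

8. The forecast gave theta > beta > delta > alpha > zeta at 2.5 min and theta > beta > delta > alpha > zeta at 30 s, with 78 % (58 % to 95 %) first and 25 % (17 % to 33 %) last, both above mine, and said “Catalyst order is a guess”.

9. The flasks gave theta > beta > delta > alpha > zeta, and theta > beta > delta > alpha > zeta at 30 s: theta 86.0 %, delta 35.8 %, zeta 20.4 %.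

    reagent + free catalyst → catalyst intermediate A (k = 6.66 L mol⁻¹ s⁻¹, Ea = 49.0 kJ mol⁻¹)
    substrate + catalyst intermediate A ⇌ catalyst intermediate B (K = 2.21 L mol⁻¹, k = 25.9 L mol⁻¹ s⁻¹, Ea = 37.0 kJ mol⁻¹, ΔH = 5.00 kJ mol⁻¹)
    catalyst intermediate C ⇌ by-product + catalyst intermediate D (K = 0.308 M, k = 11.1 s⁻¹, Ea = 50.0 kJ mol⁻¹, ΔH = −47.0 kJ mol⁻¹)
    catalyst intermediate B ⇌ catalyst intermediate C (K = 1.70, k = 9.43 s⁻¹, Ea = 53.0 kJ mol⁻¹, ΔH = 38.0 kJ mol⁻¹)
    2 catalyst intermediate A ⇌ resting dimer, settled at all times (K = 460 L mol⁻¹, ΔH = −35.0 kJ mol⁻¹)
    catalyst intermediate D → free catalyst + product (k = 9.09 s⁻¹, Ea = 52.0 kJ mol⁻¹)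
    (constants at 0 °C)

Theta kept 13.9 % of its substrate, which is 2.84 half-lives of 0.879 min each on average, a factor 4.87 below my 257 s for delta, where I had guessed 3 for warming and nothing for theta's extra reagent. That average half-life of theta's substrate was shorter than the 5.8 min that the making of catalyst intermediate A gave theta's reagent at 2.50 min, and at that time theta still held 56.9 % of its reagent. Counted in the same half-lives, the theta flask stopped at 1.5 min should keep 30.6 % of its substrate, and it kept 34 %.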